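(The numbers in the tables are calculated from invented constants; noise was put on by code.)

- The flask differs from Thursday's run in its catalyst, 8.4 mol% against 5.6 mol%, with the same substrates, gas and impurity, so I compared how hard each charge can push the rate.

| setting | Thursday's | Friday's | flask |
|---|---|---|---|
| left-handed substrate | 0.050 M | 0.050 M | 0.050 M |
| right-handed substrate | 0.050 M | 0.050 M | 0.050 M |
| gas | 29 mM (held) | 29 mM (held) | 29 mM (held) |
| free catalyst | 5.6 mol% | 13 mol% | 8.4 mol% |
| impurity | 0.59 mM | 0.59 mM | 0.59 mM |
| remark | run made earlier | run made earlier |  |

| run | time / min | left-handed product / % | left-handed substrate / % |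
|---|---|---|---|
| Thursday's | 1.00 | 5 | 43 |
| Thursday's | 2.00 | 16 | 36 |
| Thursday's | 3.00 | 23 | 26 |
| Thursday's | 4.00 | 27 | 21 |
| Thursday's | 5.00 | 36 | 18 |
| Thursday's | 6.00 | 40 | 12 |
| Friday's | 1.00 | 12 | 38 |
| Friday's | 2.00 | 22 | 32 |
| Friday's | 3.00 | 33 | 22 |
| Friday's | 4.00 | 40 | 11 |
| Friday's | 5.00 | 46 | 7 |
| Friday's | 6.00 | 43 | 1 |

(scatter of a reading: 2 percentage points)

- free catalyst is single-handed; left-handed substrate and right-handed substrate are mirror images of each other, charged as a racemate, each of them at the stated concentration
- at the start none of partner is dissolved
- the analysis behind the earlier runs scatters by 2 percentage points, standard deviation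
- candidate steps: partner + free catalyst + left-handed substrate -> free catalyst + left-handed product; partner + free catalyst + right-handed substrate -> free catalyst + right-handed product; free catalyst + impurity -> spent catalyst; gas <-> partner

1. apparent order in free catalyst when 20% of the left-handed substrate and right-handed substrate together are converted (percent change of the rate of making left-handed product for one percent more free catalyst charged)

- I assumed the impurity removes its own amount of catalyst; the charge of 2.80 mM on Thursday exceeds 0.59 mM, so active catalyst remains there, as in the flask with 4.20 mM.
- At one end, with the catalyst step slow, the order in charged catalyst would be charged over active catalyst: 1.16 in the flask, less than Thursday's 1.27.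
- At the other end, with gas uptake as the rate-limiting step, the order would be zero.
- I joined the ends like two time constants in series: the order is that first figure times the catalyst share, the catalyst step's fraction of the total resistance, which should also be the partner's level over saturation while partner is made as fast as it is used.
- The flask's charge lies near the geometric middle of Thursday's and Friday's, so I used the slope between those runs, taking the 2.00 min readings as my stand-in for the asked conversion.
- Averaging left-handed substrate lost and product made gave 15.0% on Thursday and 20.0% on Friday, hence a read order of 0.342 and a share of 0.294. A single reading scatters by 2 percentage points and that difference is 5 points, so this order and this share are rough readings.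
- The forecast gave 0.47, within 0.25 to 0.8, with the words “This suggests gas-to-partner transfer partly limits the rate”; my reading stood lower.

    partner + free catalyst + left-handed substrate → free catalyst + left-handed product (k = 10000 L² mol⁻² min⁻¹)
    partner + free catalyst + right-handed substrate → free catalyst + right-handed product (k = 5400 L² mol⁻² min⁻¹)
    free catalyst + impurity → spent catalyst (k = 55000 L mol⁻¹ min⁻¹)
    gas ⇌ partner, rate k4*(csat - [partner]) (kL = 0.810 min⁻¹)

- The flask gave 0.34. The asked conversion stood in the flask at 1.45 min, and a little later, at 2.50 min, its partner stood at 0.00881 M, which is 0.304 of saturation. Carrying my share to Friday's run, I scaled the ratio of transfer to catalyst resistance with active catalyst, which gave a ratio of 3.94. My estimate of Friday's order at the same conversion was 0.223.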